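I read these flasks at 3.0 min, and before charging them I must decide whether the temperature is worth choosing or whether the catalyst charge is what I have to guard.

all flasks: impurity 14 µM
- alder: left-handed substrate 2 mM; right-handed substrate 2 mM; reagent 8 mM; free catalyst 13 µM; racemization catalyst 10 µM; temperature 72 °C; run made earlier
- maple: left-handed substrate 2 mM; right-handed substrate 2 mM; reagent 8 mM; free catalyst 30 µM; racemization catalyst 10 µM; temperature 100 °C; run made earlier
- birch: left-handed substrate 2 mM; right-handed substrate 2 mM; reagent 8 mM; free catalyst 20 µM; racemization catalyst 5 µM; temperature 72 °C; run made earlier
- dusk: left-handed substrate 2.0 mM; right-handed substrate 2.0 mM; reagent 8.00 mM; free catalyst 20 µM; racemization catalyst 10 µM; temperature 60 °C; time 3.0 min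
- winter: left-handed substrate 2.0 mM; right-handed substrate 2.0 mM; reagent 8.00 mM; free catalyst 20 µM; racemization catalyst 10 µM; temperature 110 °C; time 3.0 min
- spring: left-handed substrate 2.0 mM; right-handed substrate 2.0 mM; reagent 8.00 mM; free catalyst 20 µM; racemization catalyst 10 µM; temperature 85 °C; time 3.0 min

| run | time / s | left-handed product / % | left-handed substrate / % |
|---|---|---|---|
| alder | 10.0 | 8.6 | 42.9 |
| alder | 15.0 | 9.0 | 42.1 |
| alder | 30.0 | 10.4 | 41.9 |
| alder | 40.0 | 10.3 | 42.6 |
| alder | 60.0 | 9.5 | 41.8 |
| maple | 10.0 | 37.5 | 18.4 |
| maple | 12.0 | 40.4 | 15.9 |
| maple | 15.0 | 44.9 | 13.4 |
| birch | 12.0 | 22.5 | 30.0 |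
| birch | 20.0 | 30.0 | 24.8 |
| birch | 30.0 | 36.8 | 18.7 |
| birch | 40.0 | 42.0 | 15.0 |
| birch | 60.0 | 48.9 | 10.5 |

(standard deviation of a reading: 0.5 percentage points)

- free catalyst is single-handed; left-handed substrate and right-handed substrate are mirror images of each other, charged as a racemate, each of them at the stated concentration
- steps under discussion: reagent + free catalyst + left-handed substrate -> free catalyst + left-handed product; free catalyst + impurity -> spent catalyst; left-handed substrate + racemization catalyst <-> right-handed substrate + racemization catalyst; reagent + free catalyst + right-handed substrate -> free catalyst + right-handed product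

- which flask leads in amount of left-handed product, in percent of the left-handed substrate and right-handed substrate together charged ("all alike" within 1.5 percentage points) (dusk / winter / spring / all alike)
- how much left-handed product is there at the end, in percent of the left-handed substrate and right-handed substrate together charged: dusk
- how much left-handed product is there at the end, in percent of the left-handed substrate and right-handed substrate together charged: winter
- how much left-handed product is there at the end, in percent of the left-handed substrate and right-handed substrate together charged: spring

The poisoning step takes one free catalyst for each impurity, so I carry 6.00 µM: the surplus catalyst, free catalyst charged minus impurity charged. Alder has a deficit, 13 µM against 14 µM, and its left-handed product reads 8.6% at 10.0 s and 9.5% at 60.0 s. Birch has the surplus of the new flasks, 6.00 µM, and its left-handed product climbs to 48.9%. So I keep the charge.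

Now the temperature. I take right-handed substrate equal to the left-handed reading, so the left-handed share of the product made reads 61.9% in birch at 72 °C and 61.3% in maple at 100 °C. That drop of 0.60 percentage points is less than the margin of 1.5 points, but it is read from scattered readings, and maple differs from birch in free catalyst and racemization catalyst as well as in temperature.

Unconverted substrate is the small correction. Birch's left-handed substrate falls at 0.0219 s⁻¹, and carrying that rate on gives an estimate of 0.761% per hand at 3.0 min. My reckoning is therefore about 61.0% in each flask, all alike, although dusk and winter lie outside the temperatures of the runs, and I would not spend effort on the temperature.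

The forecast gives 62% for dusk, 59.7% for winter and 61.5% for spring with dusk ahead, “Lower temperature keeps selectivity but loses some conversion, so the lead is slim.”; I differ on the lead. The flasks give 62.6% for dusk, 61.9% for winter and 62.5% for spring, and the verdict is all alike.

    reagent + free catalyst + left-handed substrate → free catalyst + left-handed product (k = 8.30 × 10⁵ M⁻² s⁻¹, Ea = 8.00 kJ mol⁻¹)
    free catalyst + impurity → spent catalyst (k = 69000 M⁻¹ s⁻¹, Ea = 13.0 kJ mol⁻¹)
    left-handed substrate + racemization catalyst ⇌ right-handed substrate + racemization catalyst, rate k3*[racemization catalyst]*[left-handed substrate] forward; the back reaction follows from the equilibrium constant (k = 7400 M⁻¹ s⁻¹, Ea = 14.0 kJ mol⁻¹)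
    reagent + free catalyst + right-handed substrate → free catalyst + right-handed product (k = 4.10 × 10⁵ M⁻² s⁻¹, Ea = 11.0 kJ mol⁻¹)
    (constants at 60 °C)

At 3.00 min spring holds 30.0% of the free catalyst charged, the surplus as a share of the charge being 30.0%, with impurity, the limiting reagent of the poisoning, at 0%. Spring has not come to rest, for it still holds 0.853% of left-handed and 0.901% of right-handed substrate. By 30.0 min left-handed product has gained 2.3 points in dusk, 1.1 points in spring and 0.52 points in winter. With 0.012 mM of free catalyst, the same flask as spring has a deficit: the surplus reckoning leaves 14.3% of the impurity, and that flask shows 14.3%, with free catalyst at 0%, left-handed product at 7.46% and left-handed substrate at 44.2%.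

(Readings and results were generated by integration with constants of no real substance; scatter was added.)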